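## Retrosynthetic overview

1. The plan rests on C6, the allylic carbinol carbon of the ten-membered carbocycle (C1–C10). It lies between the Z C4=C5 alkene and C7 with its C11(=C13)–C12 acrylate branch, and the C5–C6 bond is cut to a Z-iodoalkene at C5 and an aldehyde at C6 (NiCl2/CrCl2 ring closure).
2. Ring order: the 3(2H)-furanone (O, C10, C1, C2, C3) first, then the ten-membered ring by the C5–C6 closure, then the 12,6-lactone from the new C6 hydroxyl and the C12 ester; the O8 ester goes on last.
3. C7–C8 is cut to the furanone C8 aldehyde and a Baylis–Hillman-derived (Z)-2-(bromomethyl)enoate (C6, C7, C11–C13), joined by indium-mediated allylation.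
4. The furanone comes from a citramalate-derived methyl ketone (C1, C2, C8–C10, C14) and (Z)-3-iodo-2-methylprop-2-enal (C3–C5, C15) by aldol addition, oxidation and cyclodehydration; the side-chain acid comes from prenyl acetate.

Key step: step 19

Remark: atoms carry germacranolide locants (C1 furanone carbonyl, C2=C3, C4(C15)=C5, C6–C9, C10(C14) with the ring oxygen joining C3 and C10, C11=C13, C12 carboxyl), and 2-[(4-methoxybenzyl)oxy]acetaldehyde is taken to be a purchasable aldehyde.

## Route

Step 1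
Reactants: 1 (S)-citramalic acid
Product: 2 2-[(4S)-2,2,4-trimethyl-5-oxo-1,3-dioxolan-4-yl]acetic acid
Conditions: 2,2-dimethoxypropane, PPTS (cat.), rt
Reagents that add atoms: 2,2-dimethoxypropane, COC(C)(C)OC
Why: Acid-catalysed transacetalisation (acetonide formation) ties the tertiary hydroxyl and its own carboxyl into a five-membered dioxolanone and leaves only the CH2CO2H carboxyl free; the C10 stereocentre is not touched.

Step 2
Reactants: 2 2-[(4S)-2,2,4-trimethyl-5-oxo-1,3-dioxolan-4-yl]acetic acid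
Product: 3 (5S)-5-(2-hydroxyethyl)-2,2,5-trimethyl-1,3-dioxolan-4-one
Conditions: BH3·SMe2, THF, 0 °C to rt; neutral H2O work-up
Reagents that add atoms: none
Why: Chemoselective borane reduction takes the free carboxylic acid much faster than the dioxolanone ester and gives the future C8 as a primary alcohol; neutral work-up avoids translactonisation.

Step 3
Reactants: 3 (5S)-5-(2-hydroxyethyl)-2,2,5-trimethyl-1,3-dioxolan-4-one
Product: 4 (5S)-5-{2-[(tert-butyldiphenylsilyl)oxy]ethyl}-2,2,5-trimethyl-1,3-dioxolan-4-one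
Conditions: TBDPSCl, imidazole, CH2Cl2, rt
Reagents that add atoms: tert-butyl(chloro)diphenylsilane, CC(C)(C)[Si](Cl)(c1ccccc1)c1ccccc1
Why: Standard silylation of the primary alcohol; the robust silyl ether is chosen to survive the enolate, oxidation and acid steps that follow.

Step 4
Reactants: 4 (5S)-5-{2-[(tert-butyldiphenylsilyl)oxy]ethyl}-2,2,5-trimethyl-1,3-dioxolan-4-one
Product: 5 (2S)-4-[(tert-butyldiphenylsilyl)oxy]-2-hydroxy-N-methoxy-N,2-dimethylbutanamide
Conditions: MeNH(OMe)·HCl, iPrMgCl, THF, −20 to 0 °C; H2O work-up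
Reagents that add atoms: N,O-dimethylhydroxylamine hydrochloride, CNOC.Cl
Why: Weinreb amide formation by aminolysis of the activated dioxolanone ester with the chloromagnesium amide, which expels acetone and frees the tertiary C10 hydroxyl.

Step 5
Reactants: 5 (2S)-4-[(tert-butyldiphenylsilyl)oxy]-2-hydroxy-N-methoxy-N,2-dimethylbutanamide
Product: 6 (3S)-5-[(tert-butyldiphenylsilyl)oxy]-3-hydroxy-3-methylpentan-2-one
Conditions: MeMgBr (excess), THF, 0 °C; then H2O
Reagents that add atoms: methylmagnesium bromide, C[Mg]Br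
Why: Grignard addition to a Weinreb amide stops at the ketone because the chelated tetrahedral intermediate lasts until work-up; one equivalent is taken by the tertiary hydroxyl, and the new methyl group is C2.

Step 6
Reactants: 6 (3S)-5-[(tert-butyldiphenylsilyl)oxy]-3-hydroxy-3-methylpentan-2-one
Product: 7 (3S)-5-[(tert-butyldiphenylsilyl)oxy]-3-methyl-3-[(trimethylsilyl)oxy]pentan-2-one
Conditions: TMSCl, imidazole, DMF, rt
Reagents that add atoms: chlorotrimethylsilane, C[Si](C)(C)Cl
Why: Silylation of the tertiary alcohol removes the acidic proton so that the methyl ketone can be enolised cleanly; the conditions are too mild to form a silyl enol ether.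

Step 7
Reactants: 8 propargyl alcohol
Product: 10 (Z)-3-iodo-2-methylprop-2-en-1-ol, via alkenylmagnesium alkoxide 9 (not isolated)
Conditions: MeMgBr, CuI (cat.), THF/Et2O, −10 °C to rt; then I2, −10 °C; then H2O
Reagents that add atoms: methylmagnesium bromide, C[Mg]Br; iodine, II
Why: Copper-catalysed carbomagnesiation of the magnesium alkoxide adds methyl to C2 and magnesium to C3 in an anti sense, with magnesium held cis to the CH2O group in a five-membered chelate, and iodinolysis with retention gives the Z-iodoalkene (C3, C4, C15, C5).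

Step 8
Reactants: 10 (Z)-3-iodo-2-methylprop-2-en-1-ol
Product: 11 (Z)-3-iodo-2-methylprop-2-enal
Conditions: activated MnO2, CH2Cl2, rt, dark; filtered solution used at once
Reagents that add atoms: none
Why: Neutral MnO2 oxidation of the allylic alcohol gives the Z-iodoenal, which is kept cold and dark in solution because it can drift to the E isomer on standing.

Step 9
Reactants: 7 (3S)-5-[(tert-butyldiphenylsilyl)oxy]-3-methyl-3-[(trimethylsilyl)oxy]pentan-2-one; 11 (Z)-3-iodo-2-methylprop-2-enal
Product: 13 (3S,7Z)-1-[(tert-butyldiphenylsilyl)oxy]-6-hydroxy-8-iodo-3,7-dimethyl-3-[(trimethylsilyl)oxy]oct-7-en-4-one (both C6 epimers of this octenone), via lithium enolate 12 (not isolated)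
Conditions: LiN(iPr)2, THF, −78 °C; then 11, −78 °C; then AcOH
Reagents that add atoms: none
Why: The kinetic lithium enolate of the methyl ketone (its only enolisable position) adds 1,2 to the enal in an aldol addition that forms C2–C3; the new carbinol centre is oxidised in the next step, so its configuration does not matter.

Step 10
Reactants: 13 (3S,7Z)-1-[(tert-butyldiphenylsilyl)oxy]-6-hydroxy-8-iodo-3,7-dimethyl-3-[(trimethylsilyl)oxy]oct-7-en-4-one
Product: 16 (2S)-2-{2-[(tert-butyldiphenylsilyl)oxy]ethyl}-5-[(1Z)-1-iodoprop-1-en-2-yl]-2-methylfuran-3(2H)-one, via silyloxy diketone 14 (not isolated), via hydroxy diketone 15 (not isolated)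
Conditions: Dess–Martin periodinane, CH2Cl2, 0 °C; then TsOH·H2O (cat.), CH2Cl2, rt, dark
Reagents that add atoms: none
Why: Dess–Martin oxidation gives the 1,3-diketone, and acid then removes the tertiary silyl ether and drives 5-exo hemiketalisation of the C10 hydroxyl onto the C3 carbonyl and dehydration to the 3(2H)-furanone (alpha'-hydroxy-1,3-diketone cyclodehydration); working without base and without isolating the diketone should keep its enol oxygen from displacing iodide at C5, and mild acid in the dark should preserve the Z geometry.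

Step 11
Reactants: 16 (2S)-2-{2-[(tert-butyldiphenylsilyl)oxy]ethyl}-5-[(1Z)-1-iodoprop-1-en-2-yl]-2-methylfuran-3(2H)-one
Product: 17 (2S)-2-(2-hydroxyethyl)-5-[(1Z)-1-iodoprop-1-en-2-yl]-2-methylfuran-3(2H)-one
Conditions: HF·pyridine, pyridine, THF, 0 °C to rt
Reagents that add atoms: none
Why: Fluoride-mediated desilylation of the primary silyl ether under buffered conditions, which leave the furanone and the iodoalkene alone.

Step 12
Reactants: 17 (2S)-2-(2-hydroxyethyl)-5-[(1Z)-1-iodoprop-1-en-2-yl]-2-methylfuran-3(2H)-one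
Product: 18 2-[(2S)-5-[(1Z)-1-iodoprop-1-en-2-yl]-2-methyl-3-oxo-2,3-dihydrofuran-2-yl]acetaldehyde
Conditions: Dess–Martin periodinane, NaHCO3, CH2Cl2, 0 °C; used crude
Reagents that add atoms: none
Why: Buffered Dess–Martin oxidation gives the C8 aldehyde without a base strong enough to cause beta-elimination of the furanone oxygen.

Step 13
Reactants: 19 2-[(4-methoxybenzyl)oxy]acetaldehyde; 20 methyl acrylate
Product: 21 methyl 3-hydroxy-4-[(4-methoxybenzyl)oxy]-2-methylidenebutanoate (racemic)
Conditions: DABCO, 1,4-dioxane/H2O (1:1), rt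
Reagents that add atoms: none
Why: Morita–Baylis–Hillman reaction, in which DABCO adds to the acrylate and the resulting enolate attacks the activated alpha-alkoxy aldehyde; the carbinol centre is removed in the next step.

Step 14
Reactants: 21 methyl 3-hydroxy-4-[(4-methoxybenzyl)oxy]-2-methylidenebutanoate
Product: 22 methyl (2Z)-2-(bromomethyl)-4-[(4-methoxybenzyl)oxy]but-2-enoate
Conditions: NBS, Me2S, CH2Cl2, 0 °C to rt
Reagents that add atoms: N-bromosuccinimide, O=C1CCC(=O)N1Br
Why: Bromodimethylsulfonium activation of the allylic alcohol and SN2' attack of bromide give the rearranged primary allylic bromide as the favoured Z isomer, with the CH2O group trans to the ester.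

Step 15
Reactants: 18 2-[(2S)-5-[(1Z)-1-iodoprop-1-en-2-yl]-2-methyl-3-oxo-2,3-dihydrofuran-2-yl]acetaldehyde; 22 methyl (2Z)-2-(bromomethyl)-4-[(4-methoxybenzyl)oxy]but-2-enoate
Product: 24 methyl (3S,4R)-4-hydroxy-5-[(2S)-5-[(1Z)-1-iodoprop-1-en-2-yl]-2-methyl-3-oxo-2,3-dihydrofuran-2-yl]-3-{[(4-methoxybenzyl)oxy]methyl}-2-methylidenepentanoate (7S,8R,10S by target locants), via allylindium dibromide 23 (not isolated)
Conditions: indium powder, THF/H2O (1:1), rt; chromatography
Reagents that add atoms: none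
Why: Barbier-type 2-(alkoxycarbonyl)allylation in which the allylindium adds through its gamma-carbon in a Zimmerman–Traxler chair, the Z-configured allyl unit giving the syn C7/C8 relationship; the remote C10 centre is not expected to decide which aldehyde face reacts, so 24 is to be separated by chromatography from its (7R,8S,10S) syn diastereomer.

Step 16
Reactants: 24 methyl (3S,4R)-4-hydroxy-5-[(2S)-5-[(1Z)-1-iodoprop-1-en-2-yl]-2-methyl-3-oxo-2,3-dihydrofuran-2-yl]-3-{[(4-methoxybenzyl)oxy]methyl}-2-methylidenepentanoate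
Product: 25 methyl (3S,4R)-4-[(tert-butyldimethylsilyl)oxy]-5-[(2S)-5-[(1Z)-1-iodoprop-1-en-2-yl]-2-methyl-3-oxo-2,3-dihydrofuran-2-yl]-3-{[(4-methoxybenzyl)oxy]methyl}-2-methylidenepentanoate
Conditions: TBSOTf, 2,6-lutidine, CH2Cl2, −78 °C
Reagents that add atoms: tert-butyldimethylsilyl trifluoromethanesulfonate, CC(C)(C)[Si](C)(C)OS(=O)(=O)C(F)(F)F
Why: Silyl triflate silylation of the hindered secondary C8 hydroxyl at low temperature, done at once so that it cannot lactonise onto the C12 ester.

Step 17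
Reactants: 25 methyl (3S,4R)-4-[(tert-butyldimethylsilyl)oxy]-5-[(2S)-5-[(1Z)-1-iodoprop-1-en-2-yl]-2-methyl-3-oxo-2,3-dihydrofuran-2-yl]-3-{[(4-methoxybenzyl)oxy]methyl}-2-methylidenepentanoate
Product: 26 methyl (3S,4R)-4-[(tert-butyldimethylsilyl)oxy]-3-(hydroxymethyl)-5-[(2S)-5-[(1Z)-1-iodoprop-1-en-2-yl]-2-methyl-3-oxo-2,3-dihydrofuran-2-yl]-2-methylidenepentanoate
Conditions: DDQ, CH2Cl2/pH 7 phosphate buffer, 0 °C; crude product taken on at once
Reagents that add atoms: none
Why: Oxidative cleavage of the 4-methoxybenzyl ether by DDQ (hydride abstraction, then hydrolysis of the oxocarbenium ion) leaves the silyl ether, iodoalkene and acrylate intact; buffering and immediate use keep the freed C6 alcohol from closing onto the C12 ester.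

Step 18
Reactants: 26 methyl (3S,4R)-4-[(tert-butyldimethylsilyl)oxy]-3-(hydroxymethyl)-5-[(2S)-5-[(1Z)-1-iodoprop-1-en-2-yl]-2-methyl-3-oxo-2,3-dihydrofuran-2-yl]-2-methylidenepentanoate
Product: 27 methyl (3R,4R)-4-[(tert-butyldimethylsilyl)oxy]-3-formyl-5-[(2S)-5-[(1Z)-1-iodoprop-1-en-2-yl]-2-methyl-3-oxo-2,3-dihydrofuran-2-yl]-2-methylidenepentanoate
Conditions: Dess–Martin periodinane, NaHCO3, CH2Cl2, 0 °C; filtered and cyclised the same day
Reagents that add atoms: none
Why: Buffered Dess–Martin oxidation gives the C6 aldehyde under non-basic conditions, so the C7 stereocentre (alpha to the aldehyde and allylic) should not epimerise and the C8 silyl ether should not eliminate.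

Step 19
Reactants: 27 methyl (3R,4R)-4-[(tert-butyldimethylsilyl)oxy]-3-formyl-5-[(2S)-5-[(1Z)-1-iodoprop-1-en-2-yl]-2-methyl-3-oxo-2,3-dihydrofuran-2-yl]-2-methylidenepentanoate
Product: 29 methyl (4Z,6R,7S,8R,10S)-8-[(tert-butyldimethylsilyl)oxy]-6-hydroxy-1-oxo-3,10-epoxygermacra-2,4,11(13)-trien-12-oate (macrocyclic C6 allylic alcohol bearing the methyl acrylate at C7), via alkenylchromium dichloride 28 (not isolated)
Conditions: CrCl2 (excess), NiCl2 (about 1 mol% of the CrCl2), degassed DMSO, rt, slow addition of 27 to high dilution; aqueous work-up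
Reagents that add atoms: none
Why: NiCl2 is reduced by CrCl2 to zerovalent nickel, which inserts into the C5–I bond; transmetallation to trivalent chromium gives alkenylchromium 28, which adds to the C6 aldehyde and leaves a chromium alkoxide that is protonated on work-up (intramolecular Nozaki–Hiyama–Kishi reaction). The closest known reaction type is the NiCl2/CrCl2 closure of iodoalkene aldehydes to nine- and ten-membered cyclic allylic alcohols, and the retention of geometry known for Z-beta-iodoenoates applies here, so C3 and C6 stay cis on C4=C5. The new C5–C6 bond closes the ten-membered carbocycle C1–C10 (a nine-membered ring if counted through the furanone oxygen) by exo-trig addition to the carbonyl. The C6 stereocentre is controlled by the adjacent C7 centre under ring constraint: the forming bond should lie anti to the C7 acrylate branch with the chromium-bound oxygen turned to the outside of the ring, away from C8 and its silyl ether, which leads to 6R, the relationship needed for the trans-lactone. The step needs chemoselectivity for the aldehyde over the furanone ketone and the acrylate, which the oxophilic, non-basic alkenylchromium provides, and ring closure over oligomerisation, which slow addition at high dilution secures. The neutral medium also protects the C7–H from epimerisation and the C8 silyl ether from beta-elimination.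

Step 20
Reactants: 29 methyl (4Z,6R,7S,8R,10S)-8-[(tert-butyldimethylsilyl)oxy]-6-hydroxy-1-oxo-3,10-epoxygermacra-2,4,11(13)-trien-12-oate
Product: 30 (4Z,6R,7S,8R,10S)-8-[(tert-butyldimethylsilyl)oxy]-1-oxo-3,10-epoxygermacra-2,4,11(13)-trien-12,6-olide
Conditions: CSA (cat.), CH2Cl2, rt
Reagents that add atoms: none
Why: Acid-catalysed intramolecular transesterification of the C6 hydroxyl onto the neighbouring methyl ester (5-exo-trig lactonisation) forms the alpha-methylene lactone, trans-fused because C6 and C7 were set that way; the C8 silyl ether rules out closure to O8.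

Step 21
Reactants: 30 (4Z,6R,7S,8R,10S)-8-[(tert-butyldimethylsilyl)oxy]-1-oxo-3,10-epoxygermacra-2,4,11(13)-trien-12,6-olide
Product: 31 (4Z,6R,7R,8R,10S)-8-hydroxy-1-oxo-3,10-epoxygermacra-2,4,11(13)-trien-12,6-olide
Conditions: HF·pyridine, pyridine, THF, 0 °C to rt
Reagents that add atoms: none
Why: Fluoride-mediated desilylation without strong base, so neither translactonisation to O8 nor conjugate addition to the methylene lactone is provoked (the C7 descriptor changes only through priorities).

Step 22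
Reactants: 32 prenyl acetate
Product: 33 (2E)-4-acetoxy-2-methylbut-2-enal
Conditions: SeO2, 1,4-dioxane, 80 °C
Reagents that add atoms: selenium dioxide, O=[Se]=O
Why: Selenium dioxide allylic oxidation (ene reaction, then [2,3]-sigmatropic shift) attacks the E-methyl group of the trisubstituted alkene and carries it on to the E-enal.

Step 23
Reactants: 33 (2E)-4-acetoxy-2-methylbut-2-enal
Product: 34 (2E)-4-acetoxy-2-methylbut-2-enoic acid
Conditions: NaClO2, NaH2PO4, 2-methylbut-2-ene, tBuOH/H2O, rt
Reagents that add atoms: sodium chlorite, [Na+].[O-]Cl=O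
Why: Pinnick oxidation converts the enal to the acid without touching the alkene geometry or the acetate, with 2-methylbut-2-ene trapping the hypochlorous acid.

Step 24
Reactants: 31 (4Z,6R,7R,8R,10S)-8-hydroxy-1-oxo-3,10-epoxygermacra-2,4,11(13)-trien-12,6-olide; 34 (2E)-4-acetoxy-2-methylbut-2-enoic acid
Product: 36 target CNP0387534.1, via mixed anhydride 35 (not isolated)
Conditions: 2,4,6-trichlorobenzoyl chloride, Et3N, toluene, rt; then 31, DMAP, toluene, rt
Reagents that add atoms: none
Why: Yamaguchi esterification, in which DMAP attacks the less hindered enoyl carbonyl of the mixed anhydride and the acylpyridinium acylates the hindered C8 hydroxyl with retention at C8; the E acid is the stable isomer and should not isomerise.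

## Compound list

1 | (S)-citramalic acid | OC(=O)[C@](C)(CC(=O)O)O | starting material
2 | 2-[(4S)-2,2,4-trimethyl-5-oxo-1,3-dioxolan-4-yl]acetic acid | CC1(C)OC(=O)[C@](C)(CC(=O)O)O1 | intermediate
3 | (5S)-5-(2-hydroxyethyl)-2,2,5-trimethyl-1,3-dioxolan-4-one | CC1(C)OC(=O)[C@](C)(CCO)O1 | intermediate
4 | (5S)-5-{2-[(tert-butyldiphenylsilyl)oxy]ethyl}-2,2,5-trimethyl-1,3-dioxolan-4-one | CC1(C)OC(=O)[C@](C)(CCO[Si](c2ccccc2)(c2ccccc2)C(C)(C)C)O1 | intermediate
5 | (2S)-4-[(tert-butyldiphenylsilyl)oxy]-2-hydroxy-N-methoxy-N,2-dimethylbutanamide | CON(C)C(=O)[C@](C)(CCO[Si](c1ccccc1)(c1ccccc1)C(C)(C)C)O | intermediate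
6 | (3S)-5-[(tert-butyldiphenylsilyl)oxy]-3-hydroxy-3-methylpentan-2-one | CC(=O)[C@](C)(CCO[Si](c1ccccc1)(c1ccccc1)C(C)(C)C)O | intermediate
7 | (3S)-5-[(tert-butyldiphenylsilyl)oxy]-3-methyl-3-[(trimethylsilyl)oxy]pentan-2-one | CC(=O)[C@](C)(CCO[Si](c1ccccc1)(c1ccccc1)C(C)(C)C)O[Si](C)(C)C | intermediate
8 | propargyl alcohol (prop-2-yn-1-ol) | C#CCO | starting material
9 | alkenylmagnesium alkoxide: bromomagnesium (Z)-3-(bromomagnesio)-2-methylprop-2-en-1-olate | C/C(CO[Mg]Br)=C/[Mg]Br | intermediate
10 | (Z)-3-iodo-2-methylprop-2-en-1-ol | OC/C(C)=C\I | intermediate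
11 | (Z)-3-iodo-2-methylprop-2-enal | O=C/C(C)=C\I | intermediate
12 | lithium enolate of 7 | [Li]OC(=C)[C@](C)(CCO[Si](c1ccccc1)(c1ccccc1)C(C)(C)C)O[Si](C)(C)C | intermediate
13 | (3S,7Z)-1-[(tert-butyldiphenylsilyl)oxy]-6-hydroxy-8-iodo-3,7-dimethyl-3-[(trimethylsilyl)oxy]oct-7-en-4-one, both C6 epimers | O=C(CC(O)/C(C)=C\I)[C@](C)(CCO[Si](c1ccccc1)(c1ccccc1)C(C)(C)C)O[Si](C)(C)C | intermediate
14 | silyloxy diketone: (3S,7Z)-1-[(tert-butyldiphenylsilyl)oxy]-8-iodo-3,7-dimethyl-3-[(trimethylsilyl)oxy]oct-7-ene-4,6-dione | O=C(CC(=O)/C(C)=C\I)[C@](C)(CCO[Si](c1ccccc1)(c1ccccc1)C(C)(C)C)O[Si](C)(C)C | intermediate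
15 | hydroxy diketone: (3S,7Z)-1-[(tert-butyldiphenylsilyl)oxy]-3-hydroxy-8-iodo-3,7-dimethyloct-7-ene-4,6-dione | O=C(CC(=O)/C(C)=C\I)[C@](C)(CCO[Si](c1ccccc1)(c1ccccc1)C(C)(C)C)O | intermediate
16 | (2S)-2-{2-[(tert-butyldiphenylsilyl)oxy]ethyl}-5-[(1Z)-1-iodoprop-1-en-2-yl]-2-methylfuran-3(2H)-one | CC(C)(C)[Si](c1ccccc1)(c1ccccc1)OCC[C@]1(C)OC(=CC1=O)/C(C)=C\I | intermediate
17 | (2S)-2-(2-hydroxyethyl)-5-[(1Z)-1-iodoprop-1-en-2-yl]-2-methylfuran-3(2H)-one | OCC[C@]1(C)OC(=CC1=O)/C(C)=C\I | intermediate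
18 | 2-[(2S)-5-[(1Z)-1-iodoprop-1-en-2-yl]-2-methyl-3-oxo-2,3-dihydrofuran-2-yl]acetaldehyde | O=CC[C@]1(C)OC(=CC1=O)/C(C)=C\I | intermediate
19 | 2-[(4-methoxybenzyl)oxy]acetaldehyde | O=CCOCc1ccc(OC)cc1 | starting material
20 | methyl acrylate | C=CC(=O)OC | starting material
21 | methyl 3-hydroxy-4-[(4-methoxybenzyl)oxy]-2-methylidenebutanoate (racemic) | C=C(C(=O)OC)C(O)COCc1ccc(OC)cc1 | intermediate
22 | methyl (2Z)-2-(bromomethyl)-4-[(4-methoxybenzyl)oxy]but-2-enoate | COC(=O)/C(CBr)=C/COCc1ccc(OC)cc1 | intermediate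
23 | allylindium dibromide derived from 22 | COC(=O)/C(C[In](Br)Br)=C/COCc1ccc(OC)cc1 | intermediate
24 | methyl (3S,4R)-4-hydroxy-5-[(2S)-5-[(1Z)-1-iodoprop-1-en-2-yl]-2-methyl-3-oxo-2,3-dihydrofuran-2-yl]-3-{[(4-methoxybenzyl)oxy]methyl}-2-methylidenepentanoate | COc1ccc(COC[C@H](C(=C)C(=O)OC)[C@H](O)C[C@]2(C)OC(=CC2=O)/C(C)=C\I)cc1 | intermediate
25 | methyl (3S,4R)-4-[(tert-butyldimethylsilyl)oxy]-5-[(2S)-5-[(1Z)-1-iodoprop-1-en-2-yl]-2-methyl-3-oxo-2,3-dihydrofuran-2-yl]-3-{[(4-methoxybenzyl)oxy]methyl}-2-methylidenepentanoate | COc1ccc(COC[C@H](C(=C)C(=O)OC)[C@H](O[Si](C)(C)C(C)(C)C)C[C@]2(C)OC(=CC2=O)/C(C)=C\I)cc1 | intermediate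
26 | methyl (3S,4R)-4-[(tert-butyldimethylsilyl)oxy]-3-(hydroxymethyl)-5-[(2S)-5-[(1Z)-1-iodoprop-1-en-2-yl]-2-methyl-3-oxo-2,3-dihydrofuran-2-yl]-2-methylidenepentanoate | OC[C@H](C(=C)C(=O)OC)[C@H](O[Si](C)(C)C(C)(C)C)C[C@]1(C)OC(=CC1=O)/C(C)=C\I | intermediate
27 | methyl (3R,4R)-4-[(tert-butyldimethylsilyl)oxy]-3-formyl-5-[(2S)-5-[(1Z)-1-iodoprop-1-en-2-yl]-2-methyl-3-oxo-2,3-dihydrofuran-2-yl]-2-methylidenepentanoate (key-step precursor) | O=C[C@H](C(=C)C(=O)OC)[C@H](O[Si](C)(C)C(C)(C)C)C[C@]1(C)OC(=CC1=O)/C(C)=C\I | intermediate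
28 | alkenylchromium dichloride derived from 27 (chromium on C5 in place of iodine) | O=C[C@H](C(=C)C(=O)OC)[C@H](O[Si](C)(C)C(C)(C)C)C[C@]1(C)OC(=CC1=O)/C(C)=C\[Cr](Cl)Cl | intermediate
29 | methyl (4Z,6R,7S,8R,10S)-8-[(tert-butyldimethylsilyl)oxy]-6-hydroxy-1-oxo-3,10-epoxygermacra-2,4,11(13)-trien-12-oate (key-step product) | C=C(C(=O)OC)[C@H]1[C@H](O)/C=C(/C)C2=CC(=O)[C@](C)(C[C@H]1O[Si](C)(C)C(C)(C)C)O2 | intermediate
30 | (4Z,6R,7S,8R,10S)-8-[(tert-butyldimethylsilyl)oxy]-1-oxo-3,10-epoxygermacra-2,4,11(13)-trien-12,6-olide | C=C1C(=O)O[C@@H]2/C=C(/C)C3=CC(=O)[C@](C)(C[C@@H](O[Si](C)(C)C(C)(C)C)[C@@H]12)O3 | intermediate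
31 | (4Z,6R,7R,8R,10S)-8-hydroxy-1-oxo-3,10-epoxygermacra-2,4,11(13)-trien-12,6-olide | C=C1C(=O)O[C@@H]2/C=C(/C)C3=CC(=O)[C@](C)(C[C@@H](O)[C@@H]12)O3 | intermediate
32 | prenyl acetate (3-methylbut-2-en-1-yl acetate) | CC(C)=CCOC(C)=O | starting material
33 | (2E)-4-acetoxy-2-methylbut-2-enal | O=C/C(C)=C/COC(C)=O | intermediate
34 | (2E)-4-acetoxy-2-methylbut-2-enoic acid | OC(=O)/C(C)=C/COC(C)=O | intermediate
35 | mixed anhydride of 34 with 2,4,6-trichlorobenzoic acid | O=C(OC(=O)c1c(Cl)cc(Cl)cc1Cl)/C(C)=C/COC(C)=O | intermediate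
36 | CNP0387534.1: (4Z,6R,7R,8R,10S)-8-{[(2E)-4-acetoxy-2-methylbut-2-enoyl]oxy}-1-oxo-3,10-epoxygermacra-2,4,11(13)-trien-12,6-olide | C=C1C(=O)O[C@@H]2/C=C(/C)C3=CC(=O)[C@](C)(C[C@@H](OC(=O)/C(C)=C/COC(C)=O)[C@@H]12)O3 | target

## Step count and risks

Total step count: 24.
Longest linear sequence: 18 steps (steps 1–6, 9–12, 15–21, 24).

Steps most likely to fail:

Step 19 (ring closure). The alkenylchromium may add to the other face of the aldehyde, so that the 6S carbinol forms; slow closure would also let protodeiodination and oligomerisation compete. The fallback for the wrong face sets out from 27 and returns at 30. The cyclisation is run as in step 19 and the C6 epimer is carried on as methyl (4Z,6S,7S,8R,10S)-8-[(tert-butyldimethylsilyl)oxy]-6-hydroxy-1-oxo-3,10-epoxygermacra-2,4,11(13)-trien-12-oate F1. Its methyl ester is cleaved with Me3SnOH (1,2-dichloroethane, 70 °C) to the hydroxy acid (4Z,6S,7S,8R,10S)-8-[(tert-butyldimethylsilyl)oxy]-6-hydroxy-1-oxo-3,10-epoxygermacra-2,4,11(13)-trien-12-oic acid F2. Mitsunobu lactonisation (PPh3, DIAD, toluene, high dilution) then closes the lactone by carboxylate SN2 displacement with inversion at C6 and should give 30.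

Step 15 (allylation). The remote C10 centre may give no useful discrimination between the two aldehyde faces, so that a large part of the material ends as the other syn adduct. The fallback sets out from 18 and 22 and returns at 24; it replaces substrate control by catalyst control. A nickel-free catalytic enantioselective Nozaki–Hiyama 2-(alkoxycarbonyl)allylation is used: CrCl2 (catalytic), a chiral tridentate carbazole bis(oxazoline) ligand, Mn powder, TMSCl, iPr2NEt, THF. The ligand enantiomer that delivers the 8R carbinol is chosen, and the iodoalkene is inert without nickel. The allylchromium keeps the geometry of the acrylate, so the chair transition state should again give the syn adduct. It is released as the C8 trimethylsilyl ether of 24 F3, which citric acid in MeOH cleaves to 24.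

Step 10 (oxidation and cyclodehydration). The Z-iodoalkene may isomerise under acid, or the diketone enol oxygen may attack C5 with loss of iodide (pyranone formation) before the furanone closes. The fallback sets out from 11 and 5 and returns at 16; it avoids the 1,3-diketone altogether. Iodoenal 11 is homologated with lithiated trimethylsilyldiazomethane (Colvin rearrangement; THF, −78 to 0 °C) to (1Z)-1-iodo-2-methylbut-1-en-3-yne F4. Its lithium acetylide (LiN(iPr)2, THF, −78 °C; two equivalents, the first taken by the tertiary hydroxyl) adds to Weinreb amide 5 to give the alpha'-hydroxy ynone (3S,7Z)-1-[(tert-butyldiphenylsilyl)oxy]-3-hydroxy-8-iodo-3,7-dimethyloct-7-en-5-yn-4-one F5. 5-endo-dig addition of the hydroxyl to the ynone (AgOTf cat. in CH2Cl2, or Et2NH in EtOH) should give furanone 16.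

Further compounds

F1 | step 19 | methyl (4Z,6S,7S,8R,10S)-8-[(tert-butyldimethylsilyl)oxy]-6-hydroxy-1-oxo-3,10-epoxygermacra-2,4,11(13)-trien-12-oate (C6 epimer of 29) | C=C(C(=O)OC)[C@H]1[C@@H](O)/C=C(/C)C2=CC(=O)[C@](C)(C[C@H]1O[Si](C)(C)C(C)(C)C)O2
F2 | step 19 | (4Z,6S,7S,8R,10S)-8-[(tert-butyldimethylsilyl)oxy]-6-hydroxy-1-oxo-3,10-epoxygermacra-2,4,11(13)-trien-12-oic acid | C=C(C(=O)O)[C@H]1[C@@H](O)/C=C(/C)C2=CC(=O)[C@](C)(C[C@H]1O[Si](C)(C)C(C)(C)C)O2
F3 | step 15 | C8 trimethylsilyl ether of 24 | COc1ccc(COC[C@H](C(=C)C(=O)OC)[C@H](O[Si](C)(C)C)C[C@]2(C)OC(=CC2=O)/C(C)=C\I)cc1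
F4 | step 10 | (1Z)-1-iodo-2-methylbut-1-en-3-yne | C#C/C(C)=C\I
F5 | step 10 | (3S,7Z)-1-[(tert-butyldiphenylsilyl)oxy]-3-hydroxy-8-iodo-3,7-dimethyloct-7-en-5-yn-4-one | O=C(C#C/C(C)=C\I)[C@](C)(CCO[Si](c1ccccc1)(c1ccccc1)C(C)(C)C)O
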